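## Analysis of the target

The target 20 is a (2S)-flavanone: a chroman-4-one (rings A and C) with a 4-hydroxyphenyl group (ring B) on C2. Ring A is fully substituted, with the chelated hydroxyl on C5, methoxy groups on C6 and C7, and a 3-methylbut-2-en-1-yl (prenyl) group on C8 next to O1. C2 is the only stereocentre. It is an ether carbon β to the C4 ketone and benzylic to a para-hydroxyphenyl ring, so base can erase it by E1cB opening of ring C to the chalcone, and acid can erase it by ionisation towards a quinone methide. The trisubstituted prenyl olefin does not tolerate protic acid, hydrogenation or indiscriminate oxidants, and O5 has to be told apart from the two neighbouring methyl ethers. The difficulty is therefore threefold: placing four different substituents on ring A, setting a labile C2 as one enantiomer, and finishing under conditions that are neither basic nor strongly acidic. The strategy rests on ring B: it is a 1,4-disubstituted benzene with C1' bonded to C2 and oxygen on C4'. That is the pattern a 2-siloxybutadiene (C3' to C6', oxygen on C4') leaves when it adds across a terminal alkyne on C2 (C1' and C2'). C2 can therefore be set as a small propargylic ether centre by asymmetric alkynylation of a chromone, before ring B exists.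

## Retrosynthetic reasoning

**20 to 19 (O5–CH3).** The last bond cut is the O5–methyl bond. This methyl ether is the only one peri to the C4 carbonyl, so a chelating Lewis acid can single it out. Keeping it to the end lets ring A travel as a uniform trimethoxyarene taken from 1, and keeps a free phenol para to C8 away from the oxidant used earlier. The forward reaction must remove one methyl group of three without protic acid (prenyl olefin) and without base (C2). A chelating magnesium halide is planned rather than a boron or aluminium trihalide, because the latter liberate hydrogen halide from the free phenol of 19.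

**19 to 17 (oxidation level of ring B).** Ring B is taken back to its 1,4-dihydro level, with the phenol masked as a silyl enol ether. No skeletal bond is cut. The gain is that 17 is the direct product of a cycloaddition. The forward step is a dehydrogenation by a high-potential quinone that must be faster at the doubly allylic ring CH2 groups than at the prenyl CH2 or at C2–C3.

**17 to 15 and 16 (C1'–C6' and C2'–C3').** This is the key disconnection. Cutting these two bonds of ring B leaves the terminal alkyne 15, which supplies C1' and C2', and the diene 16, which supplies C3' to C6' with the oxygen already on C4'. Cutting here rather than at C2–C1' avoids an aryl transfer to C2 and reduces the stereochemical problem to a propargylic centre. The forward reaction must join an unactivated alkyne and an electron-rich diene under neutral conditions, with the siloxy carbon para to C1'. A cobalt–diphosphine catalyst is chosen for this.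

**15 to 14, then 14 to 10 and 11 (C–Si, then C2–C(sp)).** The terminal alkyne comes from the silylalkyne 14 by protodesilylation, which must be non-basic because 14 and 15 can open by β-elimination. Cutting the C2–alkynyl bond of 14 gives the achiral chromone 10 and the alkyne 11. The forward reaction is a copper-catalysed enantioselective alkynylation of the benzopyrylium ion formed from 10 by O-silylation. It sets C2, the only stereocentre of the route.

**10 to 7 (O1–C2 and C2–C3).** C2 of the chromone is a one-carbon unit at the formic acid oxidation level. Removing it leaves the methyl ketone 7, whose phenol oxygen is still protected. The forward sequence is condensation with a formamide acetal, then acid, which unmasks the phenol and closes ring C.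

**7 to 5, 5 to 2 and 3, 2 to 1 (C4a–acyl, C8–prenyl, O-protection).** The acetyl and prenyl groups sit on the two carbons ortho to the phenol oxygen of 1, each also flanked by a methoxy group. Both are therefore sites of directed ortho-lithiation once the phenol is a methoxymethyl ether (2). Prenyl is introduced first with 3. The acyl group follows, because a ketone would not survive a second lithiation. The symmetry of 2 means the first lithiation has only one possible outcome.

## Alternatives that were turned down

**Alternative 1:** Ring A is disconnected instead of ring B. Cutting C4a–C5 and C8–C8a leads to the iododihydropyran A2, which already carries C2 and C4 of ring C as stereocentres, and to dimethyl squarate A3. In the forward direction the vinyllithium from A2 would add to one carbonyl of A3 and the alkoxide would be O-methylated. Heating would then open the cyclobutenone (4π) to a dienylketene that closes (6π) onto the dihydropyran double bond and tautomerises to the chromanol A1.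
- For it: the substitution pattern of ring A is written in by the squarate, so there is no regiochemical question. C4 is at the alcohol level, so C2 cannot be lost by β-elimination.
- Against it: A1 has OH rather than prenyl on C8, so a sulfonylation and a cross-coupling are needed at a position flanked by O1 and the C7 methoxy group. C4 must be desilylated and oxidised. The benzyl ether must be removed after the prenyl group is in place, which excludes hydrogenolysis. The 5-O-methyl group must still be cleaved. A2, with two stereocentres, is a multi-step target in itself.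
- Comparison: this plan is as strong as the chosen one on regiochemical certainty for ring A, and stronger on protecting C2 from epimerisation. The chosen route takes ring A ready-made from 1, keeps the correct oxidation level at C4 throughout, and should be about half as long.

**Alternative 2:** Ring C is disconnected at O1–C2 and C3–C4. The precursors are the salicylaldehyde A5, an orthoformate and the styrene A6. A chiral Brønsted acid would convert A5 into a 4-methoxy ortho-quinone methide (an oxocarbenium ion), which adds A6 in a [4+2] sense to give the chroman A4.
- For it: it is the most convergent plan. The whole carbon skeleton, with prenyl and ring B, is assembled in one step, and A5 is one formylation away from 5.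
- Against it: A4 is at the flavan oxidation level. The C4 methyl ether must become a ketone by benzylic oxidation of a ring whose prenyl CH2 is activated in the same way, and the C4 stereocentre is made only to be destroyed. Enantiocontrol over a cationic intermediate with a weakly binding styrene is the least secured element. The acid meets the prenyl olefin. The benzyl ether again cannot be hydrogenolysed.
- Comparison: this plan is stronger on convergence and on steps to the full skeleton. The chosen route offers in exchange the right oxidation level at C4 from the start, a C2 centre set by a catalytic reaction known for chromones, and no protecting group on ring B.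

**Alternative 3:** Ring C is disconnected at C4–C4a. The precursor is the β-aryloxy acid A8, which would be activated as a mixed anhydride, or as the acid chloride with a tin tetrahalide, and acylate the only free position of ring A to give the flavanone A7.
- For it: the closure is textbook Friedel–Crafts chemistry. Ring B arrives intact. Only one ring position is open, so the regiochemistry is certain.
- Against it: A8 needs a configurationally defined benzylic ether between a hindered, electron-rich phenol and a β-hydroxy ester, by substitution with inversion. That step competes with elimination to the cinnamate and with ionisation at the para-oxygenated benzylic carbon. The acylation conditions then expose both the prenyl olefin (cation–olefin chemistry, hydrohalogenation) and the same benzylic C–O bond (ionisation, loss of the phenol) to strong acid. The acetate and the 5-O-methyl group remain to be removed afterwards.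
- Comparison: this plan is stronger in relying only on long-established reaction types, whereas the chosen route has one cycloaddition that is new for this substrate. The chosen route offers a C2 centre formed catalytically on a preformed ring C and never exposed to a strong acid.

Key step: step 7

Remark on the chemistry: the sense of induction of the copper–bis(oxazoline) catalyst in step 5 is assumed to be reversible by choice of ligand antipode; the antipode meant is the one that delivers the alkynyl group to the Re face of C2 and so gives the (2S) product.

## Route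

**Step 1**
Reactants: 1 3,4,5-trimethoxyphenol
Product: 2 1,2,3-trimethoxy-5-(methoxymethoxy)benzene
Conditions: NaH, THF/DMF, 0 °C; MOMCl, 0 °C → rt
Reagents that add atoms: chloromethyl methyl ether, COCCl
Why: O-alkylation of the sodium phenoxide (Williamson ether synthesis); the methoxymethyl ether protects the phenol and is the directing group for the two lithiations that follow.

**Step 2**
Reactants: 2 1,2,3-trimethoxy-5-(methoxymethoxy)benzene; 3 1-bromo-3-methylbut-2-ene (prenyl bromide)
Product: 5 1,2,3-trimethoxy-5-(methoxymethoxy)-4-(3-methylbut-2-en-1-yl)benzene, via aryllithium 4 (not isolated)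
Conditions: n-BuLi, THF, 0 °C; CuI (10 mol%), 3, −78 °C → rt
Reagents that add atoms: none
Why: Directed ortho-metalation at a ring hydrogen flanked by the methoxymethoxy and a methoxy group; the two such positions are equivalent by symmetry, so one aryllithium forms, and copper-catalysed allylation with the primary allylic bromide should give the linear prenyl arene.

**Step 3**
Reactants: 5 1,2,3-trimethoxy-5-(methoxymethoxy)-4-(3-methylbut-2-en-1-yl)benzene
Product: 7 1-[2-(methoxymethoxy)-4,5,6-trimethoxy-3-(3-methylbut-2-en-1-yl)phenyl]ethan-1-one, via aryllithium 6 (not isolated)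
Conditions: n-BuLi, TMEDA, THF, −20 → 0 °C; MeC(O)N(OMe)Me, −78 → 0 °C; H2O
Reagents that add atoms: N-methoxy-N-methylacetamide, CC(=O)N(C)OC
Why: Second directed ortho-metalation at the only ring hydrogen left, again between two coordinating oxygen groups, which should favour ring over benzylic deprotonation; acylation with the N-methoxy-N-methylamide stops at the ketone because the chelated tetrahedral adduct collapses only on quench.

**Step 4**
Reactants: 7 1-[2-(methoxymethoxy)-4,5,6-trimethoxy-3-(3-methylbut-2-en-1-yl)phenyl]ethan-1-one
Product: 10 5,6,7-trimethoxy-8-(3-methylbut-2-en-1-yl)-4H-chromen-4-one, via MOM-protected enaminone 8 (not isolated), via phenolic enaminone 9 (not isolated)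
Conditions: Me2NCH(OMe)2, toluene, 100 °C; evaporate; 2 M HCl, MeOH, rt
Reagents that add atoms: N,N-dimethylformamide dimethyl acetal, COC(OC)N(C)C
Why: Enaminone route to 2,3-unsubstituted chromones: the methyl ketone condenses with the amide acetal, acid then removes the methoxymethyl group, and the freed phenol adds to the protonated vinylogous amide and expels dimethylamine (addition–elimination). Dilute acid in methanol at room temperature should leave the prenyl olefin intact, because ring closure removes the neighbouring phenol at once.

**Step 5**
Reactants: 10 5,6,7-trimethoxy-8-(3-methylbut-2-en-1-yl)-4H-chromen-4-one; 11 ethynyltrimethylsilane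
Product: 14 (S)-5,6,7-trimethoxy-8-(3-methylbut-2-en-1-yl)-2-[(trimethylsilyl)ethynyl]chroman-4-one, via siloxybenzopyrylium triflate 12 (not isolated), via silyl enol ether 13 (not isolated)
Conditions: CuI (10 mol%), chiral bis(oxazoline) ligand (12 mol%, antipode giving 2S), iPr2NEt, TBSOTf, toluene, −78 °C; then 2 M HCl, THF, rt
Reagents that add atoms: none
Why: Copper-catalysed enantioselective alkynylation of a benzopyrylium ion, a reaction type known for chromones: O-silylation of the C4 carbonyl makes C2 electrophilic and the ligand-bound copper acetylide adds there. The new C2 centre is set by the ligand, addition to the Re face giving 2S; the product is held as a silyl enol ether, which cannot open by β-elimination, until mild acid releases the ketone.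

**Step 6**
Reactants: 14 (S)-5,6,7-trimethoxy-8-(3-methylbut-2-en-1-yl)-2-[(trimethylsilyl)ethynyl]chroman-4-one
Product: 15 (S)-2-ethynyl-5,6,7-trimethoxy-8-(3-methylbut-2-en-1-yl)chroman-4-one
Conditions: AgNO3 (10 mol%), acetone/H2O/CH2Cl2, rt, dark
Reagents that add atoms: none
Why: Silver-catalysed protodesilylation of a trimethylsilylalkyne through a silver acetylide; the medium is neutral, so the base-induced opening of ring C that would racemise C2 is avoided.

**Step 7**
Reactants: 15 (S)-2-ethynyl-5,6,7-trimethoxy-8-(3-methylbut-2-en-1-yl)chroman-4-one; 16 2-(trimethylsiloxy)buta-1,3-diene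
Product: 17 (S)-5,6,7-trimethoxy-8-(3-methylbut-2-en-1-yl)-2-[4-(trimethylsiloxy)cyclohexa-1,4-dien-1-yl]chroman-4-one
Conditions: CoBr2(dppe) (10 mol%), Zn powder (20 mol%), ZnI2 (20 mol%), 16 (2 equiv), CH2Cl2, rt
Reagents that add atoms: none
Why: Zinc reduces CoBr2(dppe) from divalent to monovalent cobalt and ZnI2 abstracts halide, so a cationic cobalt–dppe fragment binds the s-cis diene 16 and the alkyne of 15 side by side. Oxidative cyclisation forms the first C–C bond and a trivalent cobaltacycle; C–C reductive elimination forms the second bond, releases the 1,4-cyclohexadiene 17 and returns monovalent cobalt. The closest known reaction type is the cobalt–diphosphine-catalysed neutral Diels–Alder reaction of unactivated terminal alkynes with 2-substituted butadienes, 2-siloxybutadienes included; only the substituent on the alkyne is new. Ring B is closed as a six-membered carbocycle in an intermolecular formal [4+2] mode, the new bonds C1'–C6' and C2'–C3' joining the alkyne carbons to the diene termini. No stereocentre is formed; C2 is a spectator and should keep its configuration, because no base is present to open ring C and ZnI2 at room temperature should not ionise the propargylic C–O bond. The selectivity needed is regiochemical: the siloxy carbon must end up para to C1', which the dppe ligand should secure by placing the two substituents far apart in the cobaltacycle, helped by the bulk of the secondary propargylic carbon. The catalyst requires a 1,3-diene and an alkyne, so the trisubstituted prenyl olefin, the aryl ketone and the methyl ethers should not react, and the excess of 16 should suppress alkyne trimerisation.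

**Step 8**
Reactants: 17 (S)-5,6,7-trimethoxy-8-(3-methylbut-2-en-1-yl)-2-[4-(trimethylsiloxy)cyclohexa-1,4-dien-1-yl]chroman-4-one
Product: 19 (S)-2-(4-hydroxyphenyl)-5,6,7-trimethoxy-8-(3-methylbut-2-en-1-yl)chroman-4-one, via aryl trimethylsilyl ether 18 (not isolated)
Conditions: DDQ (1.05 equiv), toluene, 0 °C → rt; then MeOH, citric acid (cat.), rt
Reagents that add atoms: none
Why: Quinone dehydrogenation of a 1,4-cyclohexadiene: hydride abstraction from a doubly allylic CH2 gives a siloxy-stabilised cyclohexadienyl cation that loses a ring proton and aromatises. With one equivalent at low temperature this should be much faster than oxidation of the prenyl CH2 or of C2–C3, and the aryl trimethylsilyl ether is cleaved by mild acidic methanolysis.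

**Step 9**
Reactants: 19 (S)-2-(4-hydroxyphenyl)-5,6,7-trimethoxy-8-(3-methylbut-2-en-1-yl)chroman-4-one
Product: 20 (S)-5-hydroxy-2-(4-hydroxyphenyl)-6,7-dimethoxy-8-(3-methylbut-2-en-1-yl)chroman-4-one
Conditions: MgI2·OEt2 (4 equiv), THF, 40 °C; cold 0.5 M HCl work-up
Reagents that add atoms: none
Why: Chelation-directed O-demethylation, a reaction type established for 5-methoxyflavanones including 8-prenylated ones with free phenols: magnesium bridges the C4 carbonyl and O5, and iodide removes the activated methyl group by SN2 attack, while the methoxy groups on C6 and C7 are not chelated. No hydrogen halide is formed from the free phenol, so the prenyl olefin should be safe, and no base is present to open ring C.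

## Compound list

1 | 3,4,5-trimethoxyphenol | COc1cc(O)cc(OC)c1OC | starting material
2 | 1,2,3-trimethoxy-5-(methoxymethoxy)benzene | COCOc1cc(OC)c(OC)c(OC)c1 | intermediate
3 | 1-bromo-3-methylbut-2-ene (prenyl bromide) | CC(C)=CCBr | starting material
4 | [2-(methoxymethoxy)-4,5,6-trimethoxyphenyl]lithium | [Li]c1c(OCOC)cc(OC)c(OC)c1OC | intermediate (not isolated)
5 | 1,2,3-trimethoxy-5-(methoxymethoxy)-4-(3-methylbut-2-en-1-yl)benzene | COCOc1cc(OC)c(OC)c(OC)c1CC=C(C)C | intermediate
6 | [2-(methoxymethoxy)-4,5,6-trimethoxy-3-(3-methylbut-2-en-1-yl)phenyl]lithium | [Li]c1c(OC)c(OC)c(OC)c(CC=C(C)C)c1OCOC | intermediate (not isolated)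
7 | 1-[2-(methoxymethoxy)-4,5,6-trimethoxy-3-(3-methylbut-2-en-1-yl)phenyl]ethan-1-one | CC(=O)c1c(OC)c(OC)c(OC)c(CC=C(C)C)c1OCOC | intermediate
8 | (E)-3-(dimethylamino)-1-[2-(methoxymethoxy)-4,5,6-trimethoxy-3-(3-methylbut-2-en-1-yl)phenyl]prop-2-en-1-one | CN(C)/C=C/C(=O)c1c(OC)c(OC)c(OC)c(CC=C(C)C)c1OCOC | intermediate (not isolated)
9 | (E)-3-(dimethylamino)-1-[2-hydroxy-4,5,6-trimethoxy-3-(3-methylbut-2-en-1-yl)phenyl]prop-2-en-1-one | CN(C)/C=C/C(=O)c1c(OC)c(OC)c(OC)c(CC=C(C)C)c1O | intermediate (not isolated)
10 | 5,6,7-trimethoxy-8-(3-methylbut-2-en-1-yl)-4H-chromen-4-one | COc1c(OC)c2c(c(CC=C(C)C)c1OC)OC=CC2=O | intermediate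
11 | ethynyltrimethylsilane (trimethylsilylacetylene) | C#C[Si](C)(C)C | starting material
12 | 4-(tert-butyldimethylsiloxy)-5,6,7-trimethoxy-8-(3-methylbut-2-en-1-yl)chromenylium trifluoromethanesulfonate | CC(C)=CCc1c(OC)c(OC)c(OC)c2c(O[Si](C)(C)C(C)(C)C)cc[o+]c12.[O-]S(=O)(=O)C(F)(F)F | intermediate (not isolated)
13 | (S)-4-(tert-butyldimethylsiloxy)-5,6,7-trimethoxy-8-(3-methylbut-2-en-1-yl)-2-[(trimethylsilyl)ethynyl]-2H-chromene | COc1c(OC)c2c(c(CC=C(C)C)c1OC)O[C@H](C#C[Si](C)(C)C)C=C2O[Si](C)(C)C(C)(C)C | intermediate (not isolated)
14 | (S)-5,6,7-trimethoxy-8-(3-methylbut-2-en-1-yl)-2-[(trimethylsilyl)ethynyl]chroman-4-one | COc1c(OC)c2c(c(CC=C(C)C)c1OC)O[C@H](C#C[Si](C)(C)C)CC2=O | intermediate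
15 | (S)-2-ethynyl-5,6,7-trimethoxy-8-(3-methylbut-2-en-1-yl)chroman-4-one | COc1c(OC)c2c(c(CC=C(C)C)c1OC)O[C@H](C#C)CC2=O | intermediate
16 | 2-(trimethylsiloxy)buta-1,3-diene | C=CC(=C)O[Si](C)(C)C | starting material
17 | (S)-5,6,7-trimethoxy-8-(3-methylbut-2-en-1-yl)-2-[4-(trimethylsiloxy)cyclohexa-1,4-dien-1-yl]chroman-4-one | COc1c(OC)c2c(c(CC=C(C)C)c1OC)O[C@H](C1=CCC(O[Si](C)(C)C)=CC1)CC2=O | intermediate
18 | (S)-5,6,7-trimethoxy-8-(3-methylbut-2-en-1-yl)-2-[4-(trimethylsiloxy)phenyl]chroman-4-one | COc1c(OC)c2c(c(CC=C(C)C)c1OC)O[C@H](c1ccc(O[Si](C)(C)C)cc1)CC2=O | intermediate (not isolated)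
19 | (S)-2-(4-hydroxyphenyl)-5,6,7-trimethoxy-8-(3-methylbut-2-en-1-yl)chroman-4-one | COc1c(OC)c2c(c(CC=C(C)C)c1OC)O[C@H](c1ccc(O)cc1)CC2=O | intermediate
20 | (S)-5-hydroxy-2-(4-hydroxyphenyl)-6,7-dimethoxy-8-(3-methylbut-2-en-1-yl)chroman-4-one | COc1c(O)c2c(c(CC=C(C)C)c1OC)O[C@H](c1ccc(O)cc1)CC2=O | target

## Step count and least certain steps

Total step count: 9. Longest linear sequence: 9 steps (1 to 20); compounds 3, 11 and 16 are bought.

**Step 7 (key step).** The most likely failure is a stalled or diverted cycloaddition. The C4 carbonyl, O1 and the ring-A ethers near the alkyne may hold the cobalt and stop turnover. The alkyne may trimerise. ZnI2 may degrade the two silyl enol ethers. The propargylic oxygen may erode the para preference. The fallback gives up building ring B and transfers it intact. It sets out from 10: a palladium-catalysed asymmetric conjugate addition of 4-(tert-butyldimethylsiloxy)phenylboronic acid (Pd(OCOCF3)2, chiral pyridine–oxazoline ligand, aqueous 1,2-dichloroethane, 60 °C) would give (S)-2-[4-(tert-butyldimethylsiloxy)phenyl]-5,6,7-trimethoxy-8-(3-methylbut-2-en-1-yl)chroman-4-one F1. Desilylation with HF·pyridine then returns to the route at 19.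

**Step 5.** The most likely failure is insufficient facial discrimination. The 5-methoxy group next to the siloxy group and the prenyl group next to O1 change the shape of the benzopyrylium ion on which the catalyst was developed, and the electron-rich cation is less electrophilic, which favours an unselective background addition. The fallback replaces catalyst control by resolution and sets out from 10. The same alkynylation with CuI and iPr2NEt but no chiral ligand would give racemic 5,6,7-trimethoxy-8-(3-methylbut-2-en-1-yl)-2-[(trimethylsilyl)ethynyl]chroman-4-one F2. Preparative chromatography on a chiral stationary phase would separate it, returning to the route at 14. The unwanted (R)-5,6,7-trimethoxy-8-(3-methylbut-2-en-1-yl)-2-[(trimethylsilyl)ethynyl]chroman-4-one F3 could be returned to F2 by an amine base through reversible opening of ring C.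

**Step 9.** The most likely failure is loss of configuration at C2, if the chelated magnesium Lewis acid assists opening of ring C at the temperature the demethylation needs. A second risk is further demethylation at O6 once the 5-phenoxide can chelate in the other direction. The temperature would be kept as low as conversion allows. Boron trichloride at low temperature is not relied on, because the free phenol would release hydrogen chloride next to the prenyl olefin. The fallback moves the demethylation to before C2 is stereogenic and sets out from 10:
- MgI2·OEt2 in hot THF would give 5-hydroxy-6,7-dimethoxy-8-(3-methylbut-2-en-1-yl)-4H-chromen-4-one F4.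
- TBSOTf and 2,6-lutidine would give 5-(tert-butyldimethylsiloxy)-6,7-dimethoxy-8-(3-methylbut-2-en-1-yl)-4H-chromen-4-one F5.
- The operations of step 5 would give (S)-5-(tert-butyldimethylsiloxy)-6,7-dimethoxy-8-(3-methylbut-2-en-1-yl)-2-[(trimethylsilyl)ethynyl]chroman-4-one F6.
- The operations of step 6 would give (S)-5-(tert-butyldimethylsiloxy)-2-ethynyl-6,7-dimethoxy-8-(3-methylbut-2-en-1-yl)chroman-4-one F7.
- The operations of step 7 would give (S)-5-(tert-butyldimethylsiloxy)-6,7-dimethoxy-8-(3-methylbut-2-en-1-yl)-2-[4-(trimethylsiloxy)cyclohexa-1,4-dien-1-yl]chroman-4-one F8.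
- The operations of step 8 would give (S)-5-(tert-butyldimethylsiloxy)-2-(4-hydroxyphenyl)-6,7-dimethoxy-8-(3-methylbut-2-en-1-yl)chroman-4-one F9.
- HF·pyridine would then remove the silyl group and return to the route at 20.

If the 5-silyl ether were lost early, the free 5-hydroxy compounds would converge on 20 as well.

**Step 8.** The most likely failure is over-oxidation: hydride abstraction from the prenyl CH2, which is activated by three oxygen substituents of ring A, or dehydrogenation across C2–C3 to the flavone. The fallback changes the mechanism from hydride abstraction to a palladium enolate and sets out from 17. A Saegusa–Ito oxidation (Pd(OAc)2, MeCN, rt) would convert the silyl enol ether into (S)-5,6,7-trimethoxy-8-(3-methylbut-2-en-1-yl)-2-(4-oxocyclohexa-1,5-dien-1-yl)chroman-4-one F10. This dienone tautomerises to the phenol and so returns to the route at 19.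

**Step 3.** The most likely failure is deprotonation at the wrong site: lateral lithiation of the benzylic–allylic CH2 of the prenyl group, or proton transfer from the amide to the hindered aryllithium. The fallback introduces the acetyl group before the prenyl group, without lithiation, and sets out from 1:
- Friedel–Crafts acetylation (BF3·OEt2, AcOH, 90 °C) would give 1-(2-hydroxy-4,5,6-trimethoxyphenyl)ethan-1-one F11.
- Bromination with N-bromosuccinimide at the only free ring position would give 1-(3-bromo-2-hydroxy-4,5,6-trimethoxyphenyl)ethan-1-one F12.
- A linear-selective Suzuki–Miyaura coupling with prenylboronic acid pinacol ester (Pd(OAc)2, bulky biarylphosphine, K3PO4, THF/H2O) would give 1-[2-hydroxy-4,5,6-trimethoxy-3-(3-methylbut-2-en-1-yl)phenyl]ethan-1-one F13.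
- Condensation of F13 with N,N-dimethylformamide dimethyl acetal returns to the route at 9, which acid closes to 10.

## Further compounds

F1 | step 7 | (S)-2-[4-(tert-butyldimethylsiloxy)phenyl]-5,6,7-trimethoxy-8-(3-methylbut-2-en-1-yl)chroman-4-one | COc1c(OC)c2c(c(CC=C(C)C)c1OC)O[C@H](c1ccc(O[Si](C)(C)C(C)(C)C)cc1)CC2=O
F2 | step 5 | racemic 5,6,7-trimethoxy-8-(3-methylbut-2-en-1-yl)-2-[(trimethylsilyl)ethynyl]chroman-4-one | COc1c(OC)c2c(c(CC=C(C)C)c1OC)OC(C#C[Si](C)(C)C)CC2=O
F3 | step 5 | (R)-5,6,7-trimethoxy-8-(3-methylbut-2-en-1-yl)-2-[(trimethylsilyl)ethynyl]chroman-4-one | COc1c(OC)c2c(c(CC=C(C)C)c1OC)O[C@@H](C#C[Si](C)(C)C)CC2=O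
F4 | step 9 | 5-hydroxy-6,7-dimethoxy-8-(3-methylbut-2-en-1-yl)-4H-chromen-4-one | COc1c(O)c2c(c(CC=C(C)C)c1OC)OC=CC2=O
F5 | step 9 | 5-(tert-butyldimethylsiloxy)-6,7-dimethoxy-8-(3-methylbut-2-en-1-yl)-4H-chromen-4-one | COc1c(O[Si](C)(C)C(C)(C)C)c2c(c(CC=C(C)C)c1OC)OC=CC2=O
F6 | step 9 | (S)-5-(tert-butyldimethylsiloxy)-6,7-dimethoxy-8-(3-methylbut-2-en-1-yl)-2-[(trimethylsilyl)ethynyl]chroman-4-one | COc1c(O[Si](C)(C)C(C)(C)C)c2c(c(CC=C(C)C)c1OC)O[C@H](C#C[Si](C)(C)C)CC2=O
F7 | step 9 | (S)-5-(tert-butyldimethylsiloxy)-2-ethynyl-6,7-dimethoxy-8-(3-methylbut-2-en-1-yl)chroman-4-one | COc1c(O[Si](C)(C)C(C)(C)C)c2c(c(CC=C(C)C)c1OC)O[C@H](C#C)CC2=O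
F8 | step 9 | (S)-5-(tert-butyldimethylsiloxy)-6,7-dimethoxy-8-(3-methylbut-2-en-1-yl)-2-[4-(trimethylsiloxy)cyclohexa-1,4-dien-1-yl]chroman-4-one | COc1c(O[Si](C)(C)C(C)(C)C)c2c(c(CC=C(C)C)c1OC)O[C@H](C1=CCC(O[Si](C)(C)C)=CC1)CC2=O
F9 | step 9 | (S)-5-(tert-butyldimethylsiloxy)-2-(4-hydroxyphenyl)-6,7-dimethoxy-8-(3-methylbut-2-en-1-yl)chroman-4-one | COc1c(O[Si](C)(C)C(C)(C)C)c2c(c(CC=C(C)C)c1OC)O[C@H](c1ccc(O)cc1)CC2=O
F10 | step 8 | (S)-5,6,7-trimethoxy-8-(3-methylbut-2-en-1-yl)-2-(4-oxocyclohexa-1,5-dien-1-yl)chroman-4-one | COc1c(OC)c2c(c(CC=C(C)C)c1OC)O[C@H](C1=CCC(=O)C=C1)CC2=O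
F11 | step 3 | 1-(2-hydroxy-4,5,6-trimethoxyphenyl)ethan-1-one | CC(=O)c1c(O)cc(OC)c(OC)c1OC
F12 | step 3 | 1-(3-bromo-2-hydroxy-4,5,6-trimethoxyphenyl)ethan-1-one | CC(=O)c1c(O)c(Br)c(OC)c(OC)c1OC
F13 | step 3 | 1-[2-hydroxy-4,5,6-trimethoxy-3-(3-methylbut-2-en-1-yl)phenyl]ethan-1-one | CC(=O)c1c(O)c(CC=C(C)C)c(OC)c(OC)c1OC
A1 | alternative 1 | (2S,4S)-2-[4-(benzyloxy)phenyl]-4-(tert-butyldimethylsiloxy)-5,6,7-trimethoxychroman-8-ol | COc1c(OC)c2c(c(O)c1OC)O[C@H](c1ccc(OCc3ccccc3)cc1)C[C@@H]2O[Si](C)(C)C(C)(C)C
A2 | alternative 1 | (2S,4S)-2-[4-(benzyloxy)phenyl]-4-(tert-butyldimethylsiloxy)-5-iodo-3,4-dihydro-2H-pyran | IC1=CO[C@H](c2ccc(OCc3ccccc3)cc2)C[C@@H]1O[Si](C)(C)C(C)(C)C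
A3 | alternative 1 | dimethyl squarate (3,4-dimethoxycyclobut-3-ene-1,2-dione) | COC1=C(OC)C(=O)C1=O
A4 | alternative 2 | (2S,4S)-2-[4-(benzyloxy)phenyl]-4,5,6,7-tetramethoxy-8-(3-methylbut-2-en-1-yl)chroman | COc1c(OC)c2c(c(CC=C(C)C)c1OC)O[C@H](c1ccc(OCc3ccccc3)cc1)C[C@@H]2OC
A5 | alternative 2 | 2-hydroxy-4,5,6-trimethoxy-3-(3-methylbut-2-en-1-yl)benzaldehyde | O=Cc1c(O)c(CC=C(C)C)c(OC)c(OC)c1OC
A6 | alternative 2 | 4-(benzyloxy)styrene | C=Cc1ccc(OCc2ccccc2)cc1
A7 | alternative 3 | (S)-2-(4-acetoxyphenyl)-5,6,7-trimethoxy-8-(3-methylbut-2-en-1-yl)chroman-4-one | COc1c(OC)c2c(c(CC=C(C)C)c1OC)O[C@H](c1ccc(OC(C)=O)cc1)CC2=O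
A8 | alternative 3 | (S)-3-(4-acetoxyphenyl)-3-[3,4,5-trimethoxy-2-(3-methylbut-2-en-1-yl)phenoxy]propanoic acid | COc1cc(O[C@H](c2ccc(OC(C)=O)cc2)CC(=O)O)c(CC=C(C)C)c(OC)c1OC
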